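Cuts (C1 = lactone carbonyl, chain C1–C26): the lactone C1–O5 bond; C3–C4 (propiolate + C4–C5 oxirane); C12–C13 (C13–C26 Grignard reagent + C11–C12 oxirane). A C4–C12 bis(oxirane) remains.
Enabling feature: the carbinol carbons C5 (C6 of the dihydropyranone ring), C7, C9 and C11 are all-syn and lie between the CH2 groups C4 and C12. The C4–C12 stretch therefore has a mirror plane through C8 and can be carried as a meso compound until one end is differentiated.
Forward: a cyclopentene ring is cleaved to C6–C10, and both ends grow together to C4–C12 (vinyl addition, two iodocarbonate rings, two oxiranes). One oxirane is then hydrolysed selectively, and the tail, C1–C3 and finally the six-membered lactone ring follow.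
Stereochemistry: C7/C9 come from the cis-diol of the ring and C5/C11 from 1,3-syn iodocarbonate cyclisation. The absolute sense of all four comes from the cobalt-salen hydrolysis, and C15 from Ru-BINAP hydrogenation of a β-keto ester.

Key step: step 10

Remark: locants C1–C26 are those of the target chain. CIP letters at C5–C11 change with the protecting groups although no configuration changes after step 10.
Assumption: the (S,S)-cobalt-salen complex is taken to hydrolyse (R)-2-alkyloxiranes faster, as it does for simple monoalkyl oxiranes.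

Step 1
Reactants: 1 cis-cyclopent-4-ene-1,3-diol (meso)
Product: 2 cis-3,5-bis(tert-butyldimethylsilyloxy)cyclopent-1-ene (meso)
Conditions: TBSCl (2.4 equiv), imidazole (5 equiv), DMF, 0 °C to rt
Reagents that add atoms: tert-butyldimethylsilyl chloride (TBSCl), CC(C)(C)[Si](C)(C)Cl
Why: Imidazole-promoted O-silylation masks both secondary hydroxyls so that they stay distinct from the primary hydroxyls made in step 2, and no stereocentre is touched.

Step 2
Reactants: 2 cis-3,5-bis(tert-butyldimethylsilyloxy)cyclopent-1-ene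
Product: 4 meso-(2R,4S)-2,4-bis(tert-butyldimethylsilyloxy)pentane-1,5-diol, via meso-2,4-bis(silyloxy)pentanedial 3 (not isolated)
Conditions: O3, CH2Cl2–MeOH (1:1), −78 °C; then NaBH4 (4 equiv), −78 °C to 0 °C
Reagents that add atoms: ozone, [O-][O+]=O
Why: Ozonolysis with borohydride work-up cleaves the only alkene, and the cold reduction should outrun epimerisation of the α-silyloxy aldehydes and silyl migration, so the cis-diol of the ring becomes the syn (meso) 2,4-relationship of the open C6–C10 chain.

Step 3
Reactants: 4 meso-(2R,4S)-2,4-bis(tert-butyldimethylsilyloxy)pentane-1,5-diol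
Product: 5 meso-(2R,4S)-2,4-bis(tert-butyldimethylsilyloxy)pentane-1,5-diyl bis(4-methylbenzenesulfonate)
Conditions: TsCl (2.5 equiv), pyridine, 0 °C
Reagents that add atoms: 4-methylbenzenesulfonyl chloride (TsCl), Cc1ccc(cc1)S(=O)(=O)Cl
Why: Sulfonylation of the two free primary hydroxyls installs leaving groups only on carbons that are not stereocentres.

Step 4
Reactants: 5 meso bis(tosylate)
Product: 6 meso-(2R,4S)-1,2:4,5-diepoxypentane (C6–C10)
Conditions: TBAF (2.2 equiv), THF, 0 °C to rt; short silica pad (Et2O), cold concentration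
Reagents that add atoms: none
Why: Fluoride desilylation frees each secondary alkoxide next to a primary tosylate, which closes the oxirane by 3-exo-tet Williamson displacement with the C–O bonds at C7 and C9 intact; the salts stay on silica and the volatile product is concentrated cold.

Step 5
Reactants: 6 meso-1,2:4,5-diepoxypentane; 7 vinylmagnesium bromide (3 equiv, two are incorporated)
Product: 8 meso-(4R,6S)-nona-1,8-diene-4,6-diol (C4–C12)
Conditions: CuI (15 mol %), THF, −40 °C to 0 °C; aq NH4Cl
Reagents that add atoms: none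
Why: Copper-catalysed Grignard opening of monosubstituted oxiranes occurs at the CH2 termini, so both ends are extended at once and the carbinol configurations are kept.

Step 6
Reactants: 8 meso-(4R,6S)-nona-1,8-diene-4,6-diol
Product: 10 meso-(4R,6S)-nona-1,8-diene-4,6-diyl bis(tert-butyl carbonate), via dilithium dialkoxide 9 (not isolated)
Conditions: n-BuLi (2.05 equiv), THF, −78 °C; cannulated into Boc2O (3 equiv), THF, −78 °C to 0 °C
Reagents that add atoms: di-tert-butyl dicarbonate (Boc2O), CC(C)(C)OC(=O)OC(=O)OC(C)(C)C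
Why: Alkoxide acylation by Boc2O with inverse addition into excess anhydride should make the second acylation faster than carbonate transfer between the two 1,3-related oxygens, and no stereocentre is touched.

Step 7
Reactants: 10 meso bis(tert-butyl carbonate)
Product: 11 (4S,6S)-4-(iodomethyl)-6-{[(4R,6R)-6-(iodomethyl)-2-oxo-1,3-dioxan-4-yl]methyl}-1,3-dioxan-2-one (meso, all-syn, each ring cis-4,6-disubstituted)
Conditions: IBr (2.5 equiv), toluene, −85 °C; aq Na2S2O3–NaHCO3
Reagents that add atoms: iodine monobromide, IBr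
Why: In this iodocarbonate cyclisation of homoallylic tert-butyl carbonates the carbonyl oxygen attacks the iodonium ion 6-exo and the tert-butyl group is lost; each ring closes through a chair with both substituents equatorial, which sets C5 and C11 1,3-syn to C7 and C9, and cold IBr gives the strongest kinetic syn preference.

Step 8
Reactants: 11 meso bis(iodomethyl) bis(cyclic carbonate)
Product: 12 (2S,4R)-1-[(2S)-oxiran-2-yl]-5-[(2R)-oxiran-2-yl]pentane-2,4-diol (meso, all-syn)
Conditions: K2CO3 (4 equiv), MeOH, 0 °C to rt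
Reagents that add atoms: none
Why: Carbonate methanolysis frees the alkoxides next to the CH2I groups, which close both oxiranes by 3-exo-tet displacement at the primary carbons, so no C–O bond at a stereocentre breaks.

Step 9
Reactants: 12 meso diepoxy diol
Product: 13 (4S,6R)-2,2-dimethyl-4-{[(2S)-oxiran-2-yl]methyl}-6-{[(2R)-oxiran-2-yl]methyl}-1,3-dioxane (meso, all-syn; C4–C12 with C7,C9 acetonide)
Conditions: 2,2-dimethoxypropane (5 equiv), PPTS (5 mol %), CH2Cl2, 0 °C to rt
Reagents that add atoms: 2,2-dimethoxypropane, COC(C)(C)OC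
Why: Acid-catalysed transketalisation of the syn-1,3-diol to a chair dioxane is fast under PPTS, which is mild enough to spare monosubstituted oxiranes and to outrun 6-exo attack of a free hydroxyl on the far oxirane.

Step 10
Reactants: 13 meso bis(oxirane) acetonide
Product: 14 (2R)-3-[(4S,6S)-2,2-dimethyl-6-{[(2S)-oxiran-2-yl]methyl}-1,3-dioxan-4-yl]propane-1,2-diol (C4,C5-diol, C11–C12 oxirane)
Conditions: (S,S)-(salen)Co(OAc) (2 mol %; salen = N,N'-bis(3,5-di-tert-butylsalicylidene)cyclohexane-1,2-diaminate), H2O (1.0 equiv), THF (minimum), 0 °C to rt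
Reagents that add atoms: water, O
Why: This is a Jacobsen hydrolytic kinetic resolution run as a desymmetrisation: one trivalent cobalt-salen unit binds the oxirane oxygen as a Lewis acid while a second, hydroxide-bearing unit delivers hydroxide to the unsubstituted CH2 carbon C4, so a new C4–O bond forms, only the old C4–O bond of the oxirane breaks and C5 keeps its configuration. The closest known reaction type is the cobalt-salen hydrolysis of racemic monosubstituted oxiranes and its extension to bis(oxiranes). No C–C bond forms, no ring closes (one oxirane ring opens) and no new stereocentre is created; the choice between the two enantiotopic oxiranes turns the meso array into one enantiomer and so fixes the absolute configuration of C5, C7, C9 and C11 in a single event. The selectivity needed is enantiotopic-group selectivity and it is catalyst-controlled: the two ends of 13 are locally an (R)- and an (S)-2-alkyloxirane, and the (S,S)-complex should consume the (R)-configured end, the future C4–C5, much faster. Attack at the terminal carbon is secured by both oxiranes being monosubstituted, and the acetonide keeps O7 and O9 from acting as internal nucleophiles. A molecule opened at the wrong end still carries the fast-reacting oxirane and is drained to the tetraol, so the optical purity of 14 should rise with conversion and the material is not limited to half.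

Step 11
Reactants: 15 methyl 3-oxotetradecanoate
Product: 16 methyl (3S)-3-hydroxytetradecanoate
Conditions: RuCl2[(S)-BINAP] (0.1 mol %), H2 (10 bar), MeOH, 50 °C
Reagents that add atoms: none
Why: In the Noyori asymmetric hydrogenation of a β-keto ester, chelation of ketone and ester to the Ru-(S)-BINAP hydride fixes the face of hydride delivery and sets the future C15 as S.

Step 12
Reactants: 16 methyl (3S)-3-hydroxytetradecanoate
Product: 17 methyl (3S)-3-(tert-butyldimethylsilyloxy)tetradecanoate
Conditions: TBSCl (1.3 equiv), imidazole (2.5 equiv), DMF, rt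
Reagents that add atoms: tert-butyldimethylsilyl chloride (TBSCl), CC(C)(C)[Si](C)(C)Cl
Why: O-silylation gives an ether that tolerates hydride, Grignard formation and BF3 at low temperature, and the neutral conditions avoid β-elimination.

Step 13
Reactants: 17 methyl (3S)-3-(tert-butyldimethylsilyloxy)tetradecanoate
Product: 18 (3S)-3-(tert-butyldimethylsilyloxy)tetradecan-1-ol
Conditions: DIBAL-H (2.5 equiv), CH2Cl2, −78 °C to 0 °C; aq Rochelle salt
Reagents that add atoms: none
Why: Aluminium hydride reduction takes the ester to the primary alcohol, leaves the silyl ether in place and does not touch the stereocentre.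

Step 14
Reactants: 18 (3S)-3-(tert-butyldimethylsilyloxy)tetradecan-1-ol
Product: 19 (3S)-1-bromo-3-(tert-butyldimethylsilyloxy)tetradecane (C13–C26)
Conditions: CBr4 (1.3 equiv), PPh3 (1.4 equiv), CH2Cl2, 0 °C
Reagents that add atoms: carbon tetrabromide, BrC(Br)(Br)Br
Why: The Appel reaction replaces the primary hydroxyl by bromide through an SN2 step on the alkoxyphosphonium ion under near-neutral conditions that the TBS ether survives.

Step 15
Reactants: 14 epoxy diol
Product: 20 4,5-bis(trimethylsilyl) ether of 14 (5R,7R,9S,11S; C11–C12 oxirane and C7,C9 acetonide kept)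
Conditions: TMSCl (2.5 equiv), Et3N (4 equiv), CH2Cl2, 0 °C; hexane, filtration
Reagents that add atoms: chlorotrimethylsilane (TMSCl), C[Si](C)(C)Cl
Why: Transient O-silylation removes the two acidic protons that would otherwise destroy two equivalents of the valuable Grignard reagent, and these conditions leave the oxirane alone.

Step 16
Reactants: 19 (3S)-1-bromo-3-(tert-butyldimethylsilyloxy)tetradecane (1.8 equiv); 20 bis(TMS) epoxide
Product: 23 (2R)-3-{(4S,6R)-6-[(2R,6S)-6-(tert-butyldimethylsilyloxy)-2-hydroxyheptadecyl]-2,2-dimethyl-1,3-dioxan-4-yl}propane-1,2-diol (C4–C26 triol), via Grignard reagent 21 (not isolated), via bis-TMS C11 alcohol 22 (not isolated)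
Conditions: 19, Mg, THF, 40 °C; then 20, CuI (10 mol %), THF, −30 °C to 0 °C; aq NH4Cl; then K2CO3 (0.2 equiv), MeOH, rt
Reagents that add atoms: none
Why: Copper-catalysed Grignard opening of the monosubstituted oxirane at its CH2 carbon forms C12–C13 with C11 untouched, and the TMS ethers then fall off in basic methanol, which harms neither the acetonide nor the TBS ether.

Step 17
Reactants: 23 C4–C26 triol
Product: 25 (2R,6S)-6-(tert-butyldimethylsilyloxy)-1-[(4R,6R)-2,2-dimethyl-6-{[(2R)-oxiran-2-yl]methyl}-1,3-dioxan-4-yl]heptadecan-2-ol (C4–C5 oxirane re-formed), via primary tosylate 24 (not isolated)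
Conditions: Bu2SnO (5 mol %), TsCl (1.05 equiv), Et3N (1.5 equiv), CH2Cl2, 0 °C to rt; then K2CO3 (3 equiv), MeOH, rt
Reagents that add atoms: none
Why: Stannylene-acetal-mediated tosylation picks the primary hydroxyl of the 1,2-diol over the C5 and C11 secondary hydroxyls, and base then closes the oxirane by 3-exo-tet displacement at C4, so C5 keeps its configuration.

Step 18
Reactants: 25 C4–C26 epoxy alcohol
Product: 26 (4S,6R)-4-[(2R,6S)-2,6-bis(tert-butyldimethylsilyloxy)heptadecyl]-2,2-dimethyl-6-{[(2R)-oxiran-2-yl]methyl}-1,3-dioxane (11-O-TBS ether of 25)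
Conditions: TBSCl (1.5 equiv), imidazole (3 equiv), DMF, rt
Reagents that add atoms: tert-butyldimethylsilyl chloride (TBSCl), CC(C)(C)[Si](C)(C)Cl
Why: Silylation of the last free hydroxyl under non-Lewis-acidic conditions spares the oxirane and keeps an alkoxide from consuming acetylide and BF3 in step 19.

Step 19
Reactants: 26 protected C4–C26 epoxide; 27 methyl propiolate (4 equiv)
Product: 29 methyl (5S)-6-{(4S,6S)-6-[(2R,6S)-2,6-bis(tert-butyldimethylsilyloxy)heptadecyl]-2,2-dimethyl-1,3-dioxan-4-yl}-5-hydroxyhex-2-ynoate (C1–C26), via lithium acetylide 28 (not isolated)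
Conditions: 27, n-BuLi (3.8 equiv), THF, −78 °C; BF3·OEt2 (3.8 equiv), then 26, −78 °C
Reagents that add atoms: none
Why: In the Yamaguchi–Hirao alkynylation the BF3-activated monosubstituted oxirane is opened at C4 by the lithium acetylide at −78 °C, where lithiated propiolate is stable and the acetonide and silyl ethers persist, so C3–C4 forms and C5 is untouched.

Step 20
Reactants: 29 5-hydroxy-2-ynoate
Product: 30 methyl (2Z,5S)-6-{(4S,6S)-6-[(2R,6S)-2,6-bis(tert-butyldimethylsilyloxy)heptadecyl]-2,2-dimethyl-1,3-dioxan-4-yl}-5-hydroxyhex-2-enoate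
Conditions: H2 (1 atm), Pd/CaCO3 poisoned with Pb(OAc)2 (Lindlar catalyst), quinoline, EtOAc, rt
Reagents that add atoms: none
Why: Lindlar semi-hydrogenation delivers both hydrogens to one face of the alkyne and gives the Z-enoate, with quinoline holding back over-reduction.

Step 21
Reactants: 30 Z-enoate
Product: 31 (6S)-6-[(2R,4R,6R,10S)-2,4,6,10-tetrahydroxyhenicosyl]-5,6-dihydro-2H-pyran-2-one (CNP0158746.1)
Conditions: 48% aq HF, MeCN, 0 °C to rt
Reagents that add atoms: none
Why: Aqueous HF cleaves both TBS ethers and hydrolyses the acetonide, and the same acid drives acyl substitution of the Z-configured δ-hydroxy ester by O5 to the six-membered lactone without breaking any C–O bond at a stereocentre; low temperature and short contact hold back conjugate addition of the C7 hydroxyl.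

Compound list
1 | cis-cyclopent-4-ene-1,3-diol (meso) | O[C@H]1C[C@@H](O)C=C1 | starting material
2 | cis-3,5-bis(tert-butyldimethylsilyloxy)cyclopent-1-ene (meso) | CC(C)(C)[Si](C)(C)O[C@H]1C[C@@H](O[Si](C)(C)C(C)(C)C)C=C1 | intermediate
3 | meso-(2R,4S)-2,4-bis(tert-butyldimethylsilyloxy)pentanedial (not isolated) | O=C[C@@H](O[Si](C)(C)C(C)(C)C)C[C@@H](O[Si](C)(C)C(C)(C)C)C=O | intermediate
4 | meso-(2R,4S)-2,4-bis(tert-butyldimethylsilyloxy)pentane-1,5-diol | OC[C@@H](O[Si](C)(C)C(C)(C)C)C[C@@H](O[Si](C)(C)C(C)(C)C)CO | intermediate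
5 | meso-(2R,4S)-2,4-bis(tert-butyldimethylsilyloxy)pentane-1,5-diyl bis(4-methylbenzenesulfonate) | Cc1ccc(cc1)S(=O)(=O)OC[C@@H](O[Si](C)(C)C(C)(C)C)C[C@@H](O[Si](C)(C)C(C)(C)C)COS(=O)(=O)c1ccc(C)cc1 | intermediate
6 | meso-(2R,4S)-1,2:4,5-diepoxypentane | C1[C@@H](O1)C[C@@H]1CO1 | intermediate
7 | vinylmagnesium bromide | C=C[Mg]Br | starting material
8 | meso-(4R,6S)-nona-1,8-diene-4,6-diol | C=CC[C@@H](O)C[C@@H](O)CC=C | intermediate
9 | dilithium meso-nona-1,8-diene-4,6-diolate (not isolated) | [Li+].[Li+].C=CC[C@@H]([O-])C[C@@H]([O-])CC=C | intermediate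
10 | meso-(4R,6S)-nona-1,8-diene-4,6-diyl bis(tert-butyl carbonate) | C=CC[C@@H](OC(=O)OC(C)(C)C)C[C@@H](OC(=O)OC(C)(C)C)CC=C | intermediate
11 | (4S,6S)-4-(iodomethyl)-6-{[(4R,6R)-6-(iodomethyl)-2-oxo-1,3-dioxan-4-yl]methyl}-1,3-dioxan-2-one (meso, all-syn) | IC[C@@H]1C[C@H](C[C@@H]2C[C@H](CI)OC(=O)O2)OC(=O)O1 | intermediate
12 | (2S,4R)-1-[(2S)-oxiran-2-yl]-5-[(2R)-oxiran-2-yl]pentane-2,4-diol (meso, all-syn) | C1[C@@H](O1)C[C@@H](O)C[C@@H](O)C[C@@H]1CO1 | intermediate
13 | (4S,6R)-2,2-dimethyl-4-{[(2S)-oxiran-2-yl]methyl}-6-{[(2R)-oxiran-2-yl]methyl}-1,3-dioxane (meso, all-syn) | C1[C@@H](O1)C[C@@H]2C[C@H](C[C@@H]3CO3)OC(C)(C)O2 | intermediate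
14 | (2R)-3-[(4S,6S)-2,2-dimethyl-6-{[(2S)-oxiran-2-yl]methyl}-1,3-dioxan-4-yl]propane-1,2-diol | C1[C@@H](O1)C[C@@H]2C[C@H](C[C@@H](O)CO)OC(C)(C)O2 | intermediate
15 | methyl 3-oxotetradecanoate | CCCCCCCCCCCC(=O)CC(=O)OC | starting material
16 | methyl (3S)-3-hydroxytetradecanoate | CCCCCCCCCCC[C@H](O)CC(=O)OC | intermediate
17 | methyl (3S)-3-(tert-butyldimethylsilyloxy)tetradecanoate | CCCCCCCCCCC[C@H](O[Si](C)(C)C(C)(C)C)CC(=O)OC | intermediate
18 | (3S)-3-(tert-butyldimethylsilyloxy)tetradecan-1-ol | CCCCCCCCCCC[C@H](O[Si](C)(C)C(C)(C)C)CCO | intermediate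
19 | (3S)-1-bromo-3-(tert-butyldimethylsilyloxy)tetradecane | CCCCCCCCCCC[C@H](O[Si](C)(C)C(C)(C)C)CCBr | intermediate
20 | 4,5-bis(trimethylsilyl) ether of 14 (5R,7R,9S,11S) | C1[C@@H](O1)C[C@@H]2C[C@H](C[C@@H](O[Si](C)(C)C)CO[Si](C)(C)C)OC(C)(C)O2 | intermediate
21 | [(3S)-3-(tert-butyldimethylsilyloxy)tetradecyl]magnesium bromide (not isolated) | CCCCCCCCCCC[C@H](O[Si](C)(C)C(C)(C)C)CC[Mg]Br | intermediate
22 | C4–C26 C11 alcohol with 4,5-bis(TMS) ether, 7,9-acetonide and 15-O-TBS (5R,7R,9R,11R,15S; not isolated) | CCCCCCCCCCC[C@H](O[Si](C)(C)C(C)(C)C)CCC[C@@H](O)C[C@@H]1C[C@H](C[C@@H](O[Si](C)(C)C)CO[Si](C)(C)C)OC(C)(C)O1 | intermediate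
23 | (2R)-3-{(4S,6R)-6-[(2R,6S)-6-(tert-butyldimethylsilyloxy)-2-hydroxyheptadecyl]-2,2-dimethyl-1,3-dioxan-4-yl}propane-1,2-diol | CCCCCCCCCCC[C@H](O[Si](C)(C)C(C)(C)C)CCC[C@@H](O)C[C@@H]1C[C@H](C[C@@H](O)CO)OC(C)(C)O1 | intermediate
24 | C4 4-methylbenzenesulfonate of 23 (5R,7S,9R,11R,15S; not isolated) | CCCCCCCCCCC[C@H](O[Si](C)(C)C(C)(C)C)CCC[C@@H](O)C[C@@H]1C[C@H](C[C@@H](O)COS(=O)(=O)c2ccc(C)cc2)OC(C)(C)O1 | intermediate
25 | (2R,6S)-6-(tert-butyldimethylsilyloxy)-1-[(4R,6R)-2,2-dimethyl-6-{[(2R)-oxiran-2-yl]methyl}-1,3-dioxan-4-yl]heptadecan-2-ol | CCCCCCCCCCC[C@H](O[Si](C)(C)C(C)(C)C)CCC[C@@H](O)C[C@@H]1C[C@H](C[C@@H]2CO2)OC(C)(C)O1 | intermediate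
26 | (4S,6R)-4-[(2R,6S)-2,6-bis(tert-butyldimethylsilyloxy)heptadecyl]-2,2-dimethyl-6-{[(2R)-oxiran-2-yl]methyl}-1,3-dioxane | CCCCCCCCCCC[C@H](O[Si](C)(C)C(C)(C)C)CCC[C@@H](O[Si](C)(C)C(C)(C)C)C[C@@H]1C[C@H](C[C@@H]2CO2)OC(C)(C)O1 | intermediate
27 | methyl propiolate | C#CC(=O)OC | starting material
28 | lithium 3-methoxy-3-oxoprop-1-yn-1-ide (not isolated) | [Li+].[C-]#CC(=O)OC | intermediate
29 | methyl (5S)-6-{(4S,6S)-6-[(2R,6S)-2,6-bis(tert-butyldimethylsilyloxy)heptadecyl]-2,2-dimethyl-1,3-dioxan-4-yl}-5-hydroxyhex-2-ynoate | CCCCCCCCCCC[C@H](O[Si](C)(C)C(C)(C)C)CCC[C@@H](O[Si](C)(C)C(C)(C)C)C[C@@H]1C[C@H](C[C@@H](O)CC#CC(=O)OC)OC(C)(C)O1 | intermediate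
30 | methyl (2Z,5S)-6-{(4S,6S)-6-[(2R,6S)-2,6-bis(tert-butyldimethylsilyloxy)heptadecyl]-2,2-dimethyl-1,3-dioxan-4-yl}-5-hydroxyhex-2-enoate | CCCCCCCCCCC[C@H](O[Si](C)(C)C(C)(C)C)CCC[C@@H](O[Si](C)(C)C(C)(C)C)C[C@@H]1C[C@H](C[C@@H](O)C/C=C\C(=O)OC)OC(C)(C)O1 | intermediate
31 | (6S)-6-[(2R,4R,6R,10S)-2,4,6,10-tetrahydroxyhenicosyl]-5,6-dihydro-2H-pyran-2-one | CCCCCCCCCCC[C@H](O)CCC[C@@H](O)C[C@@H](O)C[C@@H](O)C[C@@H]1CC=CC(=O)O1 | target

Total step count: 21.
Longest linear sequence: 17 (steps 1–10 and 15–21). The side-chain branch (steps 11–14) joins at step 16.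

Steps most likely to fail

Step 10. The catalyst may discriminate too weakly between the two oxirane ends, or hydrolysis may run on to the tetraol before the fast end is fully consumed. Either would cost optical purity or material. The fallback sets out from 13 and returns at 14, and it moves the desymmetrisation from the oxiranes to the primary hydroxyls.
- Both oxiranes are opened at their CH2 carbons with racemic (salen)Co(OAc) and excess water to give the meso all-syn tetraol F1.
- A lipase screened for the required sense (vinyl acetate, MTBE) acetylates one of the two enantiotopic primary hydroxyls to give the C4 monoacetate F2.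
- Bu2SnO-catalysed tosylation of the only remaining primary hydroxyl gives the C12 tosylate F3.
- K2CO3 in MeOH closes the C11–C12 oxirane and removes the acetate in the same operation, which gives 14.

Step 6. After the first acylation the neighbouring alkoxide may attack the new carbonate and close a six-membered cyclic carbonate across O7 and O9. That would remove both oxygens from the later cyclisation. The fallback sets out from 8 and returns at 11, bypassing 10. The dialkoxide 9 is saturated with CO2 to give the dilithium bis(carbonate) F4. Its anionic carbonate groups are not electrophilic and cannot be transferred. Treatment with I2 in THF then lets each carbonate oxygen attack the iodonium ion of its own homoallylic alkene through the same diequatorial chair, which gives the bis(iodocarbonate) 11 directly.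

Step 21. Once freed under acid, the C7 hydroxyl is 5,7-syn and well placed for a bridged ether. It may add in conjugate fashion to C3 of the unsaturated lactone, or lactonisation may stay incomplete. The fallback sets out from 29 and returns at 31, and it reverses the order so that acid never meets the enoate. Aqueous HF in MeCN removes the silyl ethers and the acetonide at the alkyne stage to give the pentahydroxy ynoate F5, whose linear and unactivated triple bond is not attacked under these conditions. Lindlar semi-hydrogenation under neutral conditions then gives the pentahydroxy Z-enoate F6. This should lactonise on its own through the C5 hydroxyl, the only one that can form a six-membered ring, to give 31.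

Further compounds
F1 | step 10 | 3,3'-[(4R,6S)-2,2-dimethyl-1,3-dioxane-4,6-diyl]bis(propane-1,2-diol), meso all-syn tetraol | OC[C@@H](O)C[C@@H]1C[C@H](C[C@@H](O)CO)OC(C)(C)O1
F2 | step 10 | C4 monoacetate of F1 | OC[C@@H](O)C[C@@H]1C[C@H](C[C@@H](O)COC(C)=O)OC(C)(C)O1
F3 | step 10 | C12 4-methylbenzenesulfonate of F2 | Cc1ccc(cc1)S(=O)(=O)OC[C@@H](O)C[C@@H]1C[C@H](C[C@@H](O)COC(C)=O)OC(C)(C)O1
F4 | step 6 | dilithium meso-nona-1,8-diene-4,6-diyl bis(carbonate) | [Li+].[Li+].C=CC[C@@H](OC([O-])=O)C[C@@H](OC([O-])=O)CC=C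
F5 | step 21 | methyl (5S,7S,9R,11R,15S)-5,7,9,11,15-pentahydroxyhexacos-2-ynoate | CCCCCCCCCCC[C@H](O)CCC[C@@H](O)C[C@@H](O)C[C@@H](O)C[C@@H](O)CC#CC(=O)OC
F6 | step 21 | methyl (2Z,5S,7S,9R,11R,15S)-5,7,9,11,15-pentahydroxyhexacos-2-enoate | CCCCCCCCCCC[C@H](O)CCC[C@@H](O)C[C@@H](O)C[C@@H](O)C[C@@H](O)C/C=C\C(=O)OC
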